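**Plan**
- Retrosynthesis: the interflavanyl bond C4 (upper ring C)–C6 (lower ring A) is cut first, as the union of a C4 cation with ring A. Each flavan unit is then cut at O1–C8a and C2–C3, so both halves reduce to the same two pieces: a 2-fluoro-3,4-dialkoxyphenyl ketone and 4-(benzyloxy)benzaldehyde.
- Enabling feature: C4 of ring C is bonded to C4a, ortho to C8a of ring A. At the ketone level the C4 carbonyl makes C3–H acidic (aldol to the aldehyde carbon, the future C2) and activates a fluorine on C8a for displacement by the new C2 alkoxide (O1). Fluoride leaves in the event; the PMB ether on O3 and the C4 carbonyl are helpers adjusted later.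
- Forward: ring C is closed onto ring A in one aldol/SNAr operation to give a racemic 2,3-trans flavanone whose two enantiomers are the two halves. The (2S,3S) ketone becomes the lower 2,3-trans-3,4-cis diol unit. The (2R,3R) enantiomer becomes the upper 2,3-cis unit by C4 deoxygenation, C3 inversion and C4 thio-activation. The halves are joined C4→C6 and debenzylated.
- Stereochemistry: C2/C3 relative configuration is thermodynamic in the cascade; absolute configuration comes from a RuCl[(S,S)-TsDPEN](p-cymene) transfer-hydrogenation kinetic resolution. Lower C4 is set by equatorial hydride delivery, upper C3 by oxidation/LiBH(s-Bu)3 reduction, and upper C4 by attack anti to the 2-aryl and 3-O groups.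

Key step: step 3

Remark: Weinreb amide 3 is taken as a purchasable building block; if it is not stocked it is one amidation from commercial 2-[(4-methoxybenzyl)oxy]acetic acid.

**Step 1**
Reactants: 1 3-fluorobenzene-1,2-diol
Product: 2 1,2-bis(benzyloxy)-3-fluorobenzene
Conditions: BnBr, K2CO3, DMF, 60 °C
Reagents that add atoms: benzyl bromide, BrCc1ccccc1
Why: Williamson O-alkylation of both catechol hydroxyls; no stereocentre is involved.

**Step 2**
Reactants: 2 1,2-bis(benzyloxy)-3-fluorobenzene; 3 N-methoxy-2-[(4-methoxybenzyl)oxy]-N-methylacetamide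
Product: 4 1-[3,4-bis(benzyloxy)-2-fluorophenyl]-2-[(4-methoxybenzyl)oxy]ethan-1-one
Conditions: n-BuLi, THF, −78 °C; then 3, −78 → −40 °C; aq NH4Cl
Reagents that add atoms: none
Why: Directed ortho-lithiation next to fluorine, the most acidifying substituent on the ring, followed by Weinreb ketone synthesis through the stable chelated adduct; −78 °C prevents LiF loss to the aryne and metalation of the benzyl ethers.

**Step 3**
Reactants: 4 1-[3,4-bis(benzyloxy)-2-fluorophenyl]-2-[(4-methoxybenzyl)oxy]ethan-1-one; 5 4-(benzyloxy)benzaldehyde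
Product: 7 racemic 2,3-trans-7,8-bis(benzyloxy)-2-[4-(benzyloxy)phenyl]-3-[(4-methoxybenzyl)oxy]chroman-4-one [(2S,3S) and (2R,3R)], via potassium aldolate 6 (not isolated)
Conditions: KN(SiMe3)2, THF, −78 °C; 5; 18-crown-6, −78 → 25 °C; AcOH; then NaOAc, EtOH, 60 °C
Reagents that add atoms: none
Why: Proposed new method: the potassium enolate of 4 adds through C3 to the aldehyde carbon of 5 (the future C2), and the secondary alkoxide so formed attacks the fluorine-bearing ring A carbon C8a, ortho to the aryl ketone, through a carbonyl-stabilised Meisenheimer adduct that loses fluoride; the closest known reaction types are the tandem addition–SNAr annulations of 2-fluoroaryl ketones and the base-induced O-arylative closure of 2-fluorophenyl ketones to chromones and chroman-4-ones, which have not been run as one aldol–SNAr operation on an α-alkoxy ketone. Ring C closes in a 6-exo-trig addition–elimination in which the C–F bond breaks outside the new ring. C2 and C3 are formed without absolute control on purpose, and their relative configuration is thermodynamic: the aldol is reversible, C3 of the product is epimerisable next to the ketone, and any product that opens through its enolate to the 2'-hydroxychalcone recloses in the NaOAc stage, so the mixture should drain to the diequatorial 2,3-trans flavanone. The step needs O-arylation by the C2 alkoxide to beat dehydration to the chalcone, five-ring closure through O3 and intermolecular substitution; the single fluorine activated by the ortho carbonyl, the PMB ether that silences O3 and the crown-ether-separated potassium alkoxide should secure this. The fluoride helper is lost in the event, and the C4 carbonyl and the PMB group are dealt with later (steps 4, 5 and 7).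

**Step 4**
Reactants: 7 racemic 2,3-trans flavanone
Product: 8 (2R,3S,4R)-7,8-bis(benzyloxy)-2-[4-(benzyloxy)phenyl]-3-[(4-methoxybenzyl)oxy]chroman-4-ol (reduced enantiomer) and 9 (2S,3S)-7,8-bis(benzyloxy)-2-[4-(benzyloxy)phenyl]-3-[(4-methoxybenzyl)oxy]chroman-4-one (unreacted enantiomer, recovered)
Conditions: RuCl[(S,S)-TsDPEN](p-cymene) (cat.), HCO2H/Et3N (5:2), EtOAc, 25 °C, stopped just past half conversion; chromatography
Reagents that add atoms: none
Why: Noyori–Ikariya transfer hydrogenation used as a kinetic resolution of a 2-arylchroman-4-one: the (S,S) catalyst delivers hydride to the face that gives the 4R alcohol, a trajectory anti to the 2-aryl group only in the (2R,3R) ketone, which should be reduced to 8 while (2S,3S)-9 is left, so both enantiomers of 7 are used.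

**Step 5**
Reactants: 9 (2S,3S)-flavanone
Product: 10 (2S,3R,4R)-7,8-bis(benzyloxy)-2-[4-(benzyloxy)phenyl]-3-[(4-methoxybenzyl)oxy]chroman-4-ol (2,3-trans-3,4-cis)
Conditions: LiBH(s-Bu)3, THF, −78 °C; aq NH4Cl
Reagents that add atoms: none
Why: Bulky-hydride reduction of a 3-substituted chroman-4-one: equatorial attack at C4 should give the axial alcohol cis to the equatorial 3-alkoxy group, as in the cis-selective reduction of 3-substituted chromanones, which sets lower C4.

**Step 6**
Reactants: 10 (2S,3R,4R)-chroman-4-ol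
Product: 11 (2S,3R,4R)-4,7,8-tris(benzyloxy)-2-[4-(benzyloxy)phenyl]-3-[(4-methoxybenzyl)oxy]chromane
Conditions: NaH, BnBr, Bu4NI (cat.), DMF, 0 → 25 °C
Reagents that add atoms: benzyl bromide, BrCc1ccccc1
Why: Williamson benzylation of the C4 alkoxide caps the only free hydroxyl so that 11 can act solely as a carbon nucleophile in step 13; no stereocentre is touched.

**Step 7**
Reactants: 8 (2R,3S,4R)-chroman-4-ol
Product: 12 (2R,3S)-7,8-bis(benzyloxy)-2-[4-(benzyloxy)phenyl]chroman-3-ol
Conditions: Et3SiH (excess), TFA (10% v/v), CH2Cl2, 0 °C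
Reagents that add atoms: none
Why: Ionic hydrogenation: the acid ionises the C4 hydroxyl to the ring-A-stabilised benzylic cation, which the silane reduces to CH2, and the same medium cleaves the PMB ether with the silane as cation scavenger; dilute acid keeps ring C closed and C2/C3 untouched.

**Step 8**
Reactants: 12 (2R,3S)-chroman-3-ol
Product: 13 (2R)-7,8-bis(benzyloxy)-2-[4-(benzyloxy)phenyl]chroman-3-one
Conditions: Dess–Martin periodinane, NaHCO3, CH2Cl2, 0 → 25 °C
Reagents that add atoms: none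
Why: Dess–Martin oxidation of the secondary alcohol under buffered, non-enolising conditions, as in the known conversion of benzylated 2,3-trans flavan-3-ols to flavan-3-ones; the ketone is used at once so that C2 is not epimerised.

**Step 9**
Reactants: 13 (2R)-chroman-3-one
Product: 14 (2R,3R)-7,8-bis(benzyloxy)-2-[4-(benzyloxy)phenyl]chroman-3-ol (2,3-cis)
Conditions: LiBH(s-Bu)3, THF, −78 °C; aq NH4Cl
Reagents that add atoms: none
Why: Substrate-controlled reduction in which the bulky hydride approaches the face opposite the C2 aryl group, which should give the 2,3-cis alcohol and so set upper C3, as in the trans-to-cis inversion of benzylated flavan-3-ols.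

**Step 10**
Reactants: 14 (2R,3R)-chroman-3-ol
Product: 15 (2R,3R,4S)-7,8-bis(benzyloxy)-2-[4-(benzyloxy)phenyl]-4-(2-ethoxyethoxy)chroman-3-ol
Conditions: DDQ, 2-ethoxyethanol, CH2Cl2, 25 °C
Reagents that add atoms: 2-ethoxyethanol, CCOCCO
Why: Benzylic oxidation: DDQ abstracts hydride from C4 (para to the 7-benzyloxy group, ortho to O1) and the cation is trapped by the alcohol anti to the 2-aryl and 3-OH face, as known for benzylated flavan-3-ols.

**Step 11**
Reactants: 15 4-(2-ethoxyethoxy)chroman-3-ol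
Product: 16 (2R,3S,4S)-4-(benzylsulfanyl)-7,8-bis(benzyloxy)-2-[4-(benzyloxy)phenyl]chroman-3-ol
Conditions: BnSH, BF3·OEt2, CH2Cl2, −78 → −20 °C
Reagents that add atoms: phenylmethanethiol, SCc1ccccc1
Why: Lewis-acid ionisation of the C4 ether and capture of the cation by the thiol anti to the cis 2-aryl and 3-OH groups (thiolysis of a flavan C4 leaving group); this installs a group that a thiophile can activate while C4 ethers stay inert.

**Step 12**
Reactants: 16 4-(benzylsulfanyl)chroman-3-ol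
Product: 17 (2R,3S,4S)-4-(benzylsulfanyl)-3,7,8-tris(benzyloxy)-2-[4-(benzyloxy)phenyl]chromane
Conditions: NaH, BnBr, DMF, 0 °C
Reagents that add atoms: benzyl bromide, BrCc1ccccc1
Why: Williamson benzylation of the 3-OH removes the last oxygen nucleophile so that the buffered coupling can only form a C–C bond.

**Step 13**
Reactants: 17 4-(benzylsulfanyl)chromane (electrophile); 11 penta-O-protected lower unit (nucleophile)
Product: 18 protected dimer: the (2R,3R)-3,7,8-tris(benzyloxy)-2-[4-(benzyloxy)phenyl]chroman-4-yl unit bonded through C4 (3,4-trans) to C6 of (2S,3R,4R)-4,7,8-tris(benzyloxy)-2-[4-(benzyloxy)phenyl]-3-[(4-methoxybenzyl)oxy]chromane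
Conditions: AgBF4, 2,6-di-tert-butyl-4-methylpyridine, 4 Å MS, THF, −20 → 0 °C; 17 added slowly to 11 (2 equiv, excess recovered)
Reagents that add atoms: none
Why: Thiophilic activation: monovalent silver removes the benzylthio group to give the C4 benzylic cation, which C6 of 11 (para to O1, ortho to the 7-benzyloxy group) attacks in a Friedel–Crafts alkylation from the face anti to the 2-aryl and 3-benzyloxy groups, which sets upper C4; the pyridine base takes up HBF4 so that the C4 benzyl ether of 11 does not ionise.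

**Step 14**
Reactants: 18 protected dimer
Product: 19 (2R,3R,4S)-2-(4-hydroxyphenyl)-4-[(2S,3R,4R)-3,4,7,8-tetrahydroxy-2-(4-hydroxyphenyl)chroman-6-yl]chromane-3,7,8-triol (target)
Conditions: H2 (1 atm), Pd(OH)2/C, THF/MeOH, 25 °C
Reagents that add atoms: none
Why: Hydrogenolysis of the eight benzyl ethers and the PMB ether at their primary O–CH2Ar bonds, which cleave faster than the secondary ring C4–O bond under neutral conditions; no stereocentre is touched.

**Compound list**
1 | 3-fluorobenzene-1,2-diol | Oc1cccc(F)c1O | starting material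
2 | 1,2-bis(benzyloxy)-3-fluorobenzene | Fc1cccc(OCc2ccccc2)c1OCc1ccccc1 | intermediate
3 | N-methoxy-2-[(4-methoxybenzyl)oxy]-N-methylacetamide | CON(C)C(=O)COCc1ccc(OC)cc1 | starting material
4 | 1-[3,4-bis(benzyloxy)-2-fluorophenyl]-2-[(4-methoxybenzyl)oxy]ethan-1-one | COc1ccc(COCC(=O)c2ccc(OCc3ccccc3)c(OCc3ccccc3)c2F)cc1 | intermediate
5 | 4-(benzyloxy)benzaldehyde | O=Cc1ccc(OCc2ccccc2)cc1 | starting material
6 | potassium 3-[3,4-bis(benzyloxy)-2-fluorophenyl]-1-[4-(benzyloxy)phenyl]-2-[(4-methoxybenzyl)oxy]-3-oxopropan-1-olate (racemic syn/anti mixture) | COc1ccc(COC(C([O-])c2ccc(OCc3ccccc3)cc2)C(=O)c2ccc(OCc3ccccc3)c(OCc3ccccc3)c2F)cc1.[K+] | intermediate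
7 | racemic 2,3-trans-7,8-bis(benzyloxy)-2-[4-(benzyloxy)phenyl]-3-[(4-methoxybenzyl)oxy]chroman-4-one, (2S,3S) and (2R,3R) | O=C1c2ccc(OCc3ccccc3)c(OCc3ccccc3)c2O[C@@H](c2ccc(OCc3ccccc3)cc2)[C@@H]1OCc1ccc(OC)cc1.O=C1c2ccc(OCc3ccccc3)c(OCc3ccccc3)c2O[C@H](c2ccc(OCc3ccccc3)cc2)[C@H]1OCc1ccc(OC)cc1 | intermediate
8 | (2R,3S,4R)-7,8-bis(benzyloxy)-2-[4-(benzyloxy)phenyl]-3-[(4-methoxybenzyl)oxy]chroman-4-ol | O[C@@H]1c2ccc(OCc3ccccc3)c(OCc3ccccc3)c2O[C@H](c2ccc(OCc3ccccc3)cc2)[C@H]1OCc1ccc(OC)cc1 | intermediate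
9 | (2S,3S)-7,8-bis(benzyloxy)-2-[4-(benzyloxy)phenyl]-3-[(4-methoxybenzyl)oxy]chroman-4-one | O=C1c2ccc(OCc3ccccc3)c(OCc3ccccc3)c2O[C@@H](c2ccc(OCc3ccccc3)cc2)[C@@H]1OCc1ccc(OC)cc1 | intermediate
10 | (2S,3R,4R)-7,8-bis(benzyloxy)-2-[4-(benzyloxy)phenyl]-3-[(4-methoxybenzyl)oxy]chroman-4-ol | O[C@@H]1c2ccc(OCc3ccccc3)c(OCc3ccccc3)c2O[C@@H](c2ccc(OCc3ccccc3)cc2)[C@@H]1OCc1ccc(OC)cc1 | intermediate
11 | (2S,3R,4R)-4,7,8-tris(benzyloxy)-2-[4-(benzyloxy)phenyl]-3-[(4-methoxybenzyl)oxy]chromane | C(O[C@@H]1c2ccc(OCc3ccccc3)c(OCc3ccccc3)c2O[C@@H](c2ccc(OCc3ccccc3)cc2)[C@@H]1OCc1ccc(OC)cc1)c1ccccc1 | intermediate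
12 | (2R,3S)-7,8-bis(benzyloxy)-2-[4-(benzyloxy)phenyl]chroman-3-ol | C1c2ccc(OCc3ccccc3)c(OCc3ccccc3)c2O[C@H](c2ccc(OCc3ccccc3)cc2)[C@H]1O | intermediate
13 | (2R)-7,8-bis(benzyloxy)-2-[4-(benzyloxy)phenyl]chroman-3-one | C1c2ccc(OCc3ccccc3)c(OCc3ccccc3)c2O[C@H](c2ccc(OCc3ccccc3)cc2)C1=O | intermediate
14 | (2R,3R)-7,8-bis(benzyloxy)-2-[4-(benzyloxy)phenyl]chroman-3-ol | C1c2ccc(OCc3ccccc3)c(OCc3ccccc3)c2O[C@H](c2ccc(OCc3ccccc3)cc2)[C@@H]1O | intermediate
15 | (2R,3R,4S)-7,8-bis(benzyloxy)-2-[4-(benzyloxy)phenyl]-4-(2-ethoxyethoxy)chroman-3-ol | CCOCCO[C@H]1c2ccc(OCc3ccccc3)c(OCc3ccccc3)c2O[C@H](c2ccc(OCc3ccccc3)cc2)[C@@H]1O | intermediate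
16 | (2R,3S,4S)-4-(benzylsulfanyl)-7,8-bis(benzyloxy)-2-[4-(benzyloxy)phenyl]chroman-3-ol | C(S[C@H]1c2ccc(OCc3ccccc3)c(OCc3ccccc3)c2O[C@H](c2ccc(OCc3ccccc3)cc2)[C@@H]1O)c1ccccc1 | intermediate
17 | (2R,3S,4S)-4-(benzylsulfanyl)-3,7,8-tris(benzyloxy)-2-[4-(benzyloxy)phenyl]chromane | C(S[C@H]1c2ccc(OCc3ccccc3)c(OCc3ccccc3)c2O[C@H](c2ccc(OCc3ccccc3)cc2)[C@@H]1OCc1ccccc1)c1ccccc1 | intermediate
18 | protected dimer, octa-O-benzyl 3-O-(4-methoxybenzyl) ether of 19 (PMB on the lower O3), all stereocentres as in 19 | C(c5ccccc5)Oc1ccc([C@H]2Oc3c(ccc(OCc5ccccc5)c3OCc5ccccc5)[C@H](c3cc4c(c(OCc5ccccc5)c3OCc5ccccc5)O[C@@H](c3ccc(OCc5ccccc5)cc3)[C@H](OCc6ccc(OC)cc6)[C@@H]4OCc5ccccc5)[C@H]2OCc5ccccc5)cc1 | intermediate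
19 | (2R,3R,4S)-2-(4-hydroxyphenyl)-4-[(2S,3R,4R)-3,4,7,8-tetrahydroxy-2-(4-hydroxyphenyl)chroman-6-yl]chromane-3,7,8-triol | Oc1ccc([C@H]2Oc3c(ccc(O)c3O)[C@H](c3cc4c(c(O)c3O)O[C@@H](c3ccc(O)cc3)[C@H](O)[C@@H]4O)[C@H]2O)cc1 | target

**Step count and risks**
Total steps: 14. Longest linear sequence: 12 (steps 1–4 and 7–14).

Step 3 (proposed new method). The aldolate may be lost by dehydration to the α-alkoxychalcone or by retro-aldol before it arylates, or the product may be opened by base faster than it forms. The fallback uses known chemistry, sets out from 4 and returns at 7. Fluoride of 4 is displaced by a hydroxide equivalent (acetohydroxamic acid, K2CO3, DMSO, 80 °C) to give 1-[3,4-bis(benzyloxy)-2-hydroxyphenyl]-2-[(4-methoxybenzyl)oxy]ethan-1-one F1. Claisen–Schmidt condensation of this with 5 (KOH, EtOH, 25 °C) gives (Z)-1-[3,4-bis(benzyloxy)-2-hydroxyphenyl]-3-[4-(benzyloxy)phenyl]-2-[(4-methoxybenzyl)oxy]prop-2-en-1-one F2. Buffered oxa-Michael closure (NaOAc, EtOH, reflux) then gives racemic trans 7.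

Step 4. The 3-alkoxy group may erode the rate difference between the two enantiomers, so that neither fraction is obtained enantiopure. The fallback sets out from 7 and returns at 8 and 9. Racemic 7 is separated on a polysaccharide chiral stationary phase into 9 and its enantiomer (2R,3R)-7,8-bis(benzyloxy)-2-[4-(benzyloxy)phenyl]-3-[(4-methoxybenzyl)oxy]chroman-4-one F3. F3 is reduced with NaBH4 (MeOH/THF, 0 °C; axial hydride delivery) to 8.

Step 13. The cation may alkylate C6 of ring A of a second molecule of electrophile, giving oligomers instead of the cross-coupled dimer. The fallback blocks that position with bromine, sets out from 15 and returns at 19. NBS (CH2Cl2, −78 → 0 °C) brominates C6 of ring A to give (2R,3R,4S)-7,8-bis(benzyloxy)-2-[4-(benzyloxy)phenyl]-6-bromo-4-(2-ethoxyethoxy)chroman-3-ol F4. Thiol exchange as in step 11 gives the 6-bromo analogue of 16 F5, and benzylation as in step 12 gives the 6-bromo analogue of 17 F6. Coupling with a near-stoichiometric amount of 11 under the step 13 conditions gives the 6-bromo analogue of 18 F7. Hydrogenolysis (H2, Pd(OH)2/C, NaOAc, THF/MeOH) removes the bromine with the benzyl groups and gives 19.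

**Further compounds**
F1 | step 3 | 1-[3,4-bis(benzyloxy)-2-hydroxyphenyl]-2-[(4-methoxybenzyl)oxy]ethan-1-one | COc1ccc(COCC(=O)c2ccc(OCc3ccccc3)c(OCc3ccccc3)c2O)cc1
F2 | step 3 | (Z)-1-[3,4-bis(benzyloxy)-2-hydroxyphenyl]-3-[4-(benzyloxy)phenyl]-2-[(4-methoxybenzyl)oxy]prop-2-en-1-one | O=C(c1ccc(OCc2ccccc2)c(OCc2ccccc2)c1O)/C(OCc1ccc(OC)cc1)=C/c1ccc(OCc2ccccc2)cc1
F3 | step 4 | (2R,3R)-7,8-bis(benzyloxy)-2-[4-(benzyloxy)phenyl]-3-[(4-methoxybenzyl)oxy]chroman-4-one | O=C1c2ccc(OCc3ccccc3)c(OCc3ccccc3)c2O[C@H](c2ccc(OCc3ccccc3)cc2)[C@H]1OCc1ccc(OC)cc1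
F4 | step 13 | (2R,3R,4S)-7,8-bis(benzyloxy)-2-[4-(benzyloxy)phenyl]-6-bromo-4-(2-ethoxyethoxy)chroman-3-ol | CCOCCO[C@H]1c2cc(Br)c(OCc3ccccc3)c(OCc3ccccc3)c2O[C@H](c2ccc(OCc3ccccc3)cc2)[C@@H]1O
F5 | step 13 | (2R,3S,4S)-4-(benzylsulfanyl)-7,8-bis(benzyloxy)-2-[4-(benzyloxy)phenyl]-6-bromochroman-3-ol | C(S[C@H]1c2cc(Br)c(OCc3ccccc3)c(OCc3ccccc3)c2O[C@H](c2ccc(OCc3ccccc3)cc2)[C@@H]1O)c1ccccc1
F6 | step 13 | (2R,3S,4S)-4-(benzylsulfanyl)-3,7,8-tris(benzyloxy)-2-[4-(benzyloxy)phenyl]-6-bromochromane | C(S[C@H]1c2cc(Br)c(OCc3ccccc3)c(OCc3ccccc3)c2O[C@H](c2ccc(OCc3ccccc3)cc2)[C@@H]1OCc1ccccc1)c1ccccc1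
F7 | step 13 | 6-bromo analogue of 18 (bromine on C6 of ring A of the upper unit) | C(c5ccccc5)Oc1ccc([C@H]2Oc3c(cc(Br)c(OCc5ccccc5)c3OCc5ccccc5)[C@H](c3cc4c(c(OCc5ccccc5)c3OCc5ccccc5)O[C@@H](c3ccc(OCc5ccccc5)cc3)[C@H](OCc6ccc(OC)cc6)[C@@H]4OCc5ccccc5)[C@H]2OCc5ccccc5)cc1
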